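**Retrosynthetic overview**

1. Feature: the target holds three trans 2-(4-hydroxyphenyl)-3-aryl-2,3-dihydrobenzofurans, ring L (2S,3S; 7-OH, 5-styryl), ring M (2R,3R; 6-styryl) and ring R (2S,3S; 6-OH, bonded through C4 to C3 of ring M). In each, O1, C2 with its aryl group, C3a and C7a are O1, C2, C4a and C8a of a flavanone, so a shift of the benzo carbon C4a from the carbonyl carbon C4 to C3 makes the C3–C3a bond and leaves C4 as a C3 carboxylate.
2. The E-stilbene bond is cut by a Mizoroki–Heck coupling between the C5 chloride of ring L and a 6-vinyl group on ring M; the nine phenols travel as three mesylates and six methyl ethers and are freed last.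
3. Each C3–aryl bond comes from the C3 ester via the acid and its N-hydroxyphthalimide ester by nickel-catalysed decarboxylative arylation trans to the C2 aryl group: rings L and R with 1-iodo-3,5-dimethoxybenzene, ring M C3 with the C4 bromide of ring R.
4. The three flavanones come from rhodium/chiral diene 1,4-addition of 4-(mesyloxy)phenylboronic acid to chromones made from 2-hydroxyacetophenones (2S for rings L and R, 2R for ring M).
5. Ring order: pyranone L, contracted to dihydrofuran L (step 5); pyranone M, contracted (step 10); pyranone R, contracted (step 16); no ring is formed afterwards.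

Key step: step 5

Assumption: the chiral diene is taken to deliver the aryl group to chromones with the same facial sense as to cyclic enones, so the S,S ligand is assigned to the 2S flavanones (steps 4 and 15) and the R,R ligand to the 2R flavanone (step 9); if the first batch shows the opposite sense, the two ligand antipodes are exchanged.

**Route**

Step 1
Reactants: 1 (4-hydroxyphenyl)boronic acid
Product: 2 [4-(methylsulfonyloxy)phenyl]boronic acid
Conditions: MsCl, Et3N, THF, 0 °C to rt; then 1 M HCl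
Reagents that add atoms: methanesulfonyl chloride, CS(=O)(=O)Cl
Why: O-sulfonylation of the phenol, with any mixed boron anhydride or boroxine hydrolysed back to the boronic acid in the acidic aqueous work-up.

Step 2
Reactants: 3 1-(2-hydroxy-3-methoxyphenyl)ethanone
Product: 4 1-(5-chloro-2-hydroxy-3-methoxyphenyl)ethanone
Conditions: NCS, DMF, rt
Reagents that add atoms: N-chlorosuccinimide, O=C1CCC(=O)N1Cl
Why: Electrophilic aromatic chlorination goes to C5, the only open site para to the phenol and meta to the acetyl group, as in the halogenation of the corresponding aldehyde.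

Step 3
Reactants: 4 1-(5-chloro-2-hydroxy-3-methoxyphenyl)ethanone
Product: 6 6-chloro-8-methoxy-4H-chromen-4-one, via enaminone 5 (not isolated)
Conditions: Me2NCH(OMe)2, toluene, 100 °C; evaporate; then conc. HCl, CH2Cl2, 40 °C
Reagents that add atoms: N,N-dimethylformamide dimethyl acetal, COC(OC)N(C)C
Why: Condensation at the acetyl methyl group gives the enaminone, and acid then drives addition of the phenol oxygen and loss of dimethylamine (enaminone route to chromones).

Step 4
Reactants: 6 6-chloro-8-methoxy-4H-chromen-4-one; 2 [4-(methylsulfonyloxy)phenyl]boronic acid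
Product: 7 4-[(2S)-6-chloro-8-methoxy-4-oxo-3,4-dihydro-2H-chromen-2-yl]phenyl methanesulfonate
Conditions: [RhCl(C2H4)2]2 (2.5 mol %), (1S,4S)-2,5-diphenylbicyclo[2.2.2]octa-2,5-diene (6 mol %), aq. KOH (10 mol %), 1,4-dioxane/H2O 10:1, 30 °C
Reagents that add atoms: none
Why: Hayashi–Miyaura asymmetric 1,4-addition, in which the aryl–rhodium species bound to the chiral diene inserts one face of the chromone C2=C3 bond and so sets C2, with low base loading and temperature chosen so that the flavanone does not racemise by retro-oxa-Michael opening.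

Step 5
Reactants: 7 4-[(2S)-6-chloro-8-methoxy-4-oxo-3,4-dihydro-2H-chromen-2-yl]phenyl methanesulfonate
Product: 9 methyl (2S,3S)-5-chloro-7-methoxy-2-[4-(methylsulfonyloxy)phenyl]-2,3-dihydro-1-benzofuran-3-carboxylate, via methyl enol ether 8 (not isolated)
Conditions: PhI(OAc)2 (1.3 equiv), conc. H2SO4 (0.5 equiv), HC(OMe)3, 0 °C to rt
Reagents that add atoms: trimethyl orthoformate, COC(OC)OC
Why: Acid-catalysed exchange with the orthoformate converts the C4 ketone into enol ether 8, which attacks the acid-activated trivalent iodine reagent at C3 on the face anti to the C2 aryl group while methanol adds to C4; the equatorial C3–I(Ph) bond is then antiperiplanar to the C4–C4a ring bond, C4a shifts from C4 to C3 with loss of iodobenzene and inversion at C3, and the dimethoxycarbenium ion left at the former C4 is demethylated to the methyl ester. The closest known reaction type is the hypervalent-iodine (or thallium trinitrate) oxidative ring contraction of flavanones to trans methyl 2-aryl-2,3-dihydrobenzofuran-3-carboxylates. The ring O1–C2–C3–C3a–C7a is closed not by a new cyclisation but by this 1,2-aryl shift, which makes the C3–C3a bond and contracts the pyranone. C2 is not touched and keeps its S configuration, and the new C3 centre is placed trans to it by anti iodination followed by inversion, trans also being the more stable arrangement of this enolisable ester. The step needs migration of C4a in preference to the C2 aryl group (isoflavone pathway) and to plain dehydrogenation (flavone pathway); C4a is activated by the ortho ring oxygen, whereas the mesyloxyphenyl group is electron-poor and migrates badly.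

Step 6
Reactants: 9 methyl (2S,3S)-5-chloro-7-methoxy-2-[4-(methylsulfonyloxy)phenyl]-2,3-dihydro-1-benzofuran-3-carboxylate
Product: 10 (2S,3S)-5-chloro-7-methoxy-2-[4-(methylsulfonyloxy)phenyl]-2,3-dihydro-1-benzofuran-3-carboxylic acid
Conditions: Me3SnOH, ClCH2CH2Cl, 80 °C; then 1 M HCl wash
Reagents that add atoms: trimethyltin hydroxide, C[Sn](C)(C)O
Why: Near-neutral tin hydroxide ester cleavage is chosen because aqueous alkali could open the ring through the ester enolate (expulsion of the C2 phenoxide, which would racemise C2) and attack the mesylate.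

Step 7
Reactants: 10 (2S,3S)-5-chloro-7-methoxy-2-[4-(methylsulfonyloxy)phenyl]-2,3-dihydro-1-benzofuran-3-carboxylic acid; 11 1-iodo-3,5-dimethoxybenzene
Product: 13 4-[(2S,3S)-5-chloro-3-(3,5-dimethoxyphenyl)-7-methoxy-2,3-dihydro-1-benzofuran-2-yl]phenyl methanesulfonate, via N-hydroxyphthalimide ester 12 (not isolated)
Conditions: N-hydroxyphthalimide, DIC, DMAP (cat.), CH2Cl2, rt; filter, evaporate; then 11, NiBr2·glyme (10 mol %), 4,4'-di-tert-butyl-2,2'-bipyridine (10 mol %), Zn, DMA, rt
Reagents that add atoms: N-hydroxyphthalimide, O=C1c2ccccc2C(=O)N1O (its atoms are held only in 12 and leave again)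
Why: Steglich-type esterification followed by nickel-catalysed reductive decarboxylative arylation (cross-electrophile coupling), in which electron transfer releases CO2 and the planar C3 benzylic radical and the aryl–nickel species from the iodide bonds to it on the face anti to the C2 aryl group, so C3 is set anew as 3S (trans) under control of C2 while the aryl chloride and mesylate are inert to zerovalent nickel/bipyridine at rt.

Step 8
Reactants: 14 1-(4-chloro-2-hydroxyphenyl)ethanone
Product: 16 7-chloro-4H-chromen-4-one, via enaminone 15 (not isolated)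
Conditions: Me2NCH(OMe)2, toluene, 100 °C; evaporate; then conc. HCl, CH2Cl2, 40 °C
Reagents that add atoms: N,N-dimethylformamide dimethyl acetal, COC(OC)N(C)C
Why: Same enaminone condensation and acid cyclisation as in step 3.

Step 9
Reactants: 16 7-chloro-4H-chromen-4-one; 2 [4-(methylsulfonyloxy)phenyl]boronic acid
Product: 17 4-[(2R)-7-chloro-4-oxo-3,4-dihydro-2H-chromen-2-yl]phenyl methanesulfonate
Conditions: [RhCl(C2H4)2]2 (2.5 mol %), (1R,4R)-2,5-diphenylbicyclo[2.2.2]octa-2,5-diene (6 mol %), aq. KOH (10 mol %), 1,4-dioxane/H2O 10:1, 30 °C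
Reagents that add atoms: none
Why: Hayashi–Miyaura asymmetric 1,4-addition as in step 4, with the antipodal diene on rhodium giving the 2R centre needed for ring M.

Step 10
Reactants: 17 4-[(2R)-7-chloro-4-oxo-3,4-dihydro-2H-chromen-2-yl]phenyl methanesulfonate
Product: 19 methyl (2R,3R)-6-chloro-2-[4-(methylsulfonyloxy)phenyl]-2,3-dihydro-1-benzofuran-3-carboxylate, via methyl enol ether 18 (not isolated)
Conditions: PhI(OAc)2 (1.3 equiv), conc. H2SO4 (0.5 equiv), HC(OMe)3, 0 °C to rt
Reagents that add atoms: trimethyl orthoformate, COC(OC)OC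
Why: Same oxidative 1,2-shift of C4a as in step 5, the ortho ring oxygen again making C4a the migrating group and anti iodination with inversion giving the trans ester with C2 retained.

Step 11
Reactants: 19 methyl (2R,3R)-6-chloro-2-[4-(methylsulfonyloxy)phenyl]-2,3-dihydro-1-benzofuran-3-carboxylate
Product: 20 (2R,3R)-6-chloro-2-[4-(methylsulfonyloxy)phenyl]-2,3-dihydro-1-benzofuran-3-carboxylic acid
Conditions: Me3SnOH, ClCH2CH2Cl, 80 °C; then 1 M HCl wash
Reagents that add atoms: trimethyltin hydroxide, C[Sn](C)(C)O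
Why: Near-neutral ester cleavage as in step 6, which avoids enolate-driven ring opening.

Step 12
Reactants: 21 1-bromo-3,5-dimethoxybenzene
Product: 22 1-(2-bromo-4,6-dimethoxyphenyl)ethanone
Conditions: AcCl, AlCl3, CH2Cl2, 0 °C
Reagents that add atoms: acetyl chloride, CC(=O)Cl
Why: Friedel–Crafts acylation at the site para to one methoxy group and ortho to the other, which is favoured over the site between the two methoxy groups, the minor 4-bromo-2,6-dimethoxy isomer being removed by crystallisation.

Step 13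
Reactants: 22 1-(2-bromo-4,6-dimethoxyphenyl)ethanone
Product: 23 1-(2-bromo-6-hydroxy-4-methoxyphenyl)ethanone
Conditions: BCl3, CH2Cl2, −78 to 0 °C; then H2O
Reagents that add atoms: none
Why: Chelation of boron between the carbonyl oxygen and the ortho methoxy group makes the Lewis-acid demethylation selective for that ether and leaves the para methoxy group.

Step 14
Reactants: 23 1-(2-bromo-6-hydroxy-4-methoxyphenyl)ethanone
Product: 25 5-bromo-7-methoxy-4H-chromen-4-one, via enaminone 24 (not isolated)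
Conditions: Me2NCH(OMe)2, toluene, 100 °C; evaporate; then conc. HCl, CH2Cl2, 40 °C
Reagents that add atoms: N,N-dimethylformamide dimethyl acetal, COC(OC)N(C)C
Why: Same enaminone condensation and acid cyclisation as in step 3, which tolerates the second ortho substituent on the acetophenone.

Step 15
Reactants: 25 5-bromo-7-methoxy-4H-chromen-4-one; 2 [4-(methylsulfonyloxy)phenyl]boronic acid
Product: 26 4-[(2S)-5-bromo-7-methoxy-4-oxo-3,4-dihydro-2H-chromen-2-yl]phenyl methanesulfonate
Conditions: [RhCl(C2H4)2]2 (3 mol %), (1S,4S)-2,5-diphenylbicyclo[2.2.2]octa-2,5-diene (7 mol %), aq. KOH (10 mol %), 1,4-dioxane/H2O 10:1, 40 °C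
Reagents that add atoms: none
Why: Hayashi–Miyaura asymmetric 1,4-addition as in step 4, the S,S diene setting the 2S centre of ring R and the aryl bromide being inert to monovalent rhodium.

Step 16
Reactants: 26 4-[(2S)-5-bromo-7-methoxy-4-oxo-3,4-dihydro-2H-chromen-2-yl]phenyl methanesulfonate
Product: 28 methyl (2S,3S)-4-bromo-6-methoxy-2-[4-(methylsulfonyloxy)phenyl]-2,3-dihydro-1-benzofuran-3-carboxylate, via methyl enol ether 27 (not isolated)
Conditions: PhI(OAc)2 (1.3 equiv), conc. H2SO4 (0.5 equiv), HC(OMe)3, 0 °C to rt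
Reagents that add atoms: trimethyl orthoformate, COC(OC)OC
Why: Same oxidative 1,2-shift as in step 5, here helped by the methoxy group para to the migrating carbon C4a, giving the trans ester with C2 retained.

Step 17
Reactants: 20 (2R,3R)-6-chloro-2-[4-(methylsulfonyloxy)phenyl]-2,3-dihydro-1-benzofuran-3-carboxylic acid; 28 methyl (2S,3S)-4-bromo-6-methoxy-2-[4-(methylsulfonyloxy)phenyl]-2,3-dihydro-1-benzofuran-3-carboxylate
Product: 30 methyl (2S,3S)-4-[(2R,3R)-6-chloro-2-[4-(methylsulfonyloxy)phenyl]-2,3-dihydro-1-benzofuran-3-yl]-6-methoxy-2-[4-(methylsulfonyloxy)phenyl]-2,3-dihydro-1-benzofuran-3-carboxylate, via N-hydroxyphthalimide ester 29 (not isolated)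
Conditions: N-hydroxyphthalimide, DIC, DMAP (cat.), CH2Cl2, rt; filter, evaporate; then 28, NiBr2·glyme (20 mol %), 4,4'-di-tert-butyl-2,2'-bipyridine (20 mol %), NaI (0.5 equiv), Zn, DMA, 40 °C
Reagents that add atoms: N-hydroxyphthalimide, O=C1c2ccccc2C(=O)N1O (its atoms are held only in 29 and leave again)
Why: Nickel-catalysed reductive decarboxylative arylation with the aryl bromide as electrophile (iodide additive), in which the C3 radical of ring M is joined to C4 of ring R on the face anti to the C2 aryl group, setting C3 of ring M as 3R (trans), while the aryl chloride and the methyl ester do not react.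

Step 18
Reactants: 30 methyl ester from step 17
Product: 31 (2S,3S)-4-[(2R,3R)-6-chloro-2-[4-(methylsulfonyloxy)phenyl]-2,3-dihydro-1-benzofuran-3-yl]-6-methoxy-2-[4-(methylsulfonyloxy)phenyl]-2,3-dihydro-1-benzofuran-3-carboxylic acid
Conditions: Me3SnOH, ClCH2CH2Cl, 80 °C; then 1 M HCl wash
Reagents that add atoms: trimethyltin hydroxide, C[Sn](C)(C)O
Why: Near-neutral tin hydroxide cleavage as in step 6, which also copes with the hindered ester and spares the three mesylates.

Step 19
Reactants: 31 carboxylic acid from step 18; 11 1-iodo-3,5-dimethoxybenzene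
Product: 33 4-[(2R,3R)-6-chloro-3-[(2S,3S)-3-(3,5-dimethoxyphenyl)-6-methoxy-2-[4-(methylsulfonyloxy)phenyl]-2,3-dihydro-1-benzofuran-4-yl]-2,3-dihydro-1-benzofuran-2-yl]phenyl methanesulfonate, via N-hydroxyphthalimide ester 32 (not isolated)
Conditions: N-hydroxyphthalimide, DIC, DMAP (cat.), CH2Cl2, rt; filter, evaporate; then 11, NiBr2·glyme (20 mol %), 4,4'-di-tert-butyl-2,2'-bipyridine (20 mol %), Zn, DMA, rt
Reagents that add atoms: N-hydroxyphthalimide, O=C1c2ccccc2C(=O)N1O (its atoms are held only in 32 and leave again)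
Why: Same reductive decarboxylative arylation as in step 7, the C3 radical of ring R taking the small dimethoxyphenyl group anti to the C2 aryl group (3S, trans) and the aryl chloride staying untouched.

Step 20
Reactants: 33 ring M/ring R chloride from step 19
Product: 34 4-[(2R,3R)-6-ethenyl-3-[(2S,3S)-3-(3,5-dimethoxyphenyl)-6-methoxy-2-[4-(methylsulfonyloxy)phenyl]-2,3-dihydro-1-benzofuran-4-yl]-2,3-dihydro-1-benzofuran-2-yl]phenyl methanesulfonate
Conditions: CH2=CH–Bpin, Pd(OAc)2 (5 mol %), SPhos (10 mol %), K3PO4, 1,4-dioxane/H2O, 80 °C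
Reagents that add atoms: 4,4,5,5-tetramethyl-2-vinyl-1,3,2-dioxaborolane, C=CB1OC(C)(C)C(C)(C)O1
Why: Suzuki–Miyaura vinylation at the only aryl chloride, which the dialkylbiarylphosphine–palladium catalyst activates at a temperature where aryl mesylates do not react.

Step 21
Reactants: 13 ring L chloride from step 7; 34 ring M/ring R styrene from step 20
Product: 35 (E)-stilbene in which C5 of ring L of 13 (chlorine replaced) is bonded to the terminal vinyl carbon of 34; tris(methanesulfonate) hexamethyl ether of the target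
Conditions: Pd2(dba)3 (3 mol %), [HP(t-Bu)3]BF4 (12 mol %), Cy2NMe, 1,4-dioxane, 110 °C
Reagents that add atoms: none
Why: Mizoroki–Heck reaction of an electron-rich aryl chloride under bulky trialkylphosphine–palladium catalysis, where syn insertion and syn β-hydride elimination give the E alkene and the mesylates are inert.

Step 22
Reactants: 35 protected stilbene from step 21
Product: 36 hexamethyl ether of the target with the three 4-hydroxyphenyl groups free
Conditions: KOH, MeOH/THF, 60 °C; then aq. NH4Cl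
Reagents that add atoms: none
Why: Alkaline S–O cleavage of the three aryl methanesulfonates leaves the methyl ethers and the stilbene alone, and any reversible quinone-methide opening of a dihydrofuran ring recloses trans to the fixed C3 centre.

Step 23
Reactants: 36 hexamethyl ether from step 22
Product: 37 target CNP0265934.1, ring L (2S,3S), ring M (2R,3R), ring R (2S,3S), E-stilbene
Conditions: BBr3 (excess), CH2Cl2, −78 °C to rt; MeOH, then H2O
Reagents that add atoms: none
Why: Lewis-acid cleavage of the six aryl methyl ethers by bromide attack on the boron-activated O-methyl groups, the usual last step for permethylated oligostilbenes, with the trans rings being the stable arrangement under these conditions.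

**Compound list**

1 | (4-hydroxyphenyl)boronic acid | OB(O)c1ccc(O)cc1 | starting material
2 | [4-(methylsulfonyloxy)phenyl]boronic acid | CS(=O)(=O)Oc1ccc(B(O)O)cc1 | intermediate
3 | 1-(2-hydroxy-3-methoxyphenyl)ethanone | CC(=O)c1cccc(OC)c1O | starting material
4 | 1-(5-chloro-2-hydroxy-3-methoxyphenyl)ethanone | CC(=O)c1cc(Cl)cc(OC)c1O | intermediate
5 | (E)-1-(5-chloro-2-hydroxy-3-methoxyphenyl)-3-(dimethylamino)prop-2-en-1-one | CN(C)/C=C/C(=O)c1cc(Cl)cc(OC)c1O | intermediate (not isolated)
6 | 6-chloro-8-methoxy-4H-chromen-4-one | COc1cc(Cl)cc2c(=O)ccoc12 | intermediate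
7 | 4-[(2S)-6-chloro-8-methoxy-4-oxo-3,4-dihydro-2H-chromen-2-yl]phenyl methanesulfonate | CS(=O)(=O)Oc1ccc([C@@H]2CC(=O)c3cc(Cl)cc(OC)c3O2)cc1 | intermediate
8 | 4-[(2S)-6-chloro-4,8-dimethoxy-2H-chromen-2-yl]phenyl methanesulfonate | CS(=O)(=O)Oc1ccc([C@@H]2C=C(OC)c3cc(Cl)cc(OC)c3O2)cc1 | intermediate (not isolated)
9 | methyl (2S,3S)-5-chloro-7-methoxy-2-[4-(methylsulfonyloxy)phenyl]-2,3-dihydro-1-benzofuran-3-carboxylate | CS(=O)(=O)Oc1ccc([C@H]2Oc3c(OC)cc(Cl)cc3[C@@H]2C(=O)OC)cc1 | intermediate
10 | (2S,3S)-5-chloro-7-methoxy-2-[4-(methylsulfonyloxy)phenyl]-2,3-dihydro-1-benzofuran-3-carboxylic acid | CS(=O)(=O)Oc1ccc([C@H]2Oc3c(OC)cc(Cl)cc3[C@@H]2C(=O)O)cc1 | intermediate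
11 | 1-iodo-3,5-dimethoxybenzene | COc1cc(I)cc(OC)c1 | starting material
12 | 1,3-dioxoisoindolin-2-yl ester of acid 10 | CS(=O)(=O)Oc1ccc([C@H]2Oc3c(OC)cc(Cl)cc3[C@@H]2C(=O)ON2C(=O)c3ccccc3C2=O)cc1 | intermediate (not isolated)
13 | 4-[(2S,3S)-5-chloro-3-(3,5-dimethoxyphenyl)-7-methoxy-2,3-dihydro-1-benzofuran-2-yl]phenyl methanesulfonate | CS(=O)(=O)Oc1ccc([C@H]2Oc3c(OC)cc(Cl)cc3[C@@H]2c2cc(OC)cc(OC)c2)cc1 | intermediate
14 | 1-(4-chloro-2-hydroxyphenyl)ethanone | CC(=O)c1ccc(Cl)cc1O | starting material
15 | (E)-1-(4-chloro-2-hydroxyphenyl)-3-(dimethylamino)prop-2-en-1-one | CN(C)/C=C/C(=O)c1ccc(Cl)cc1O | intermediate (not isolated)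
16 | 7-chloro-4H-chromen-4-one | O=c1ccoc2cc(Cl)ccc12 | intermediate
17 | 4-[(2R)-7-chloro-4-oxo-3,4-dihydro-2H-chromen-2-yl]phenyl methanesulfonate | CS(=O)(=O)Oc1ccc([C@H]2CC(=O)c3ccc(Cl)cc3O2)cc1 | intermediate
18 | 4-[(2R)-7-chloro-4-methoxy-2H-chromen-2-yl]phenyl methanesulfonate | CS(=O)(=O)Oc1ccc([C@H]2C=C(OC)c3ccc(Cl)cc3O2)cc1 | intermediate (not isolated)
19 | methyl (2R,3R)-6-chloro-2-[4-(methylsulfonyloxy)phenyl]-2,3-dihydro-1-benzofuran-3-carboxylate | CS(=O)(=O)Oc1ccc([C@@H]2Oc3cc(Cl)ccc3[C@H]2C(=O)OC)cc1 | intermediate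
20 | (2R,3R)-6-chloro-2-[4-(methylsulfonyloxy)phenyl]-2,3-dihydro-1-benzofuran-3-carboxylic acid | CS(=O)(=O)Oc1ccc([C@@H]2Oc3cc(Cl)ccc3[C@H]2C(=O)O)cc1 | intermediate
21 | 1-bromo-3,5-dimethoxybenzene | COc1cc(Br)cc(OC)c1 | starting material
22 | 1-(2-bromo-4,6-dimethoxyphenyl)ethanone | CC(=O)c1c(Br)cc(OC)cc1OC | intermediate
23 | 1-(2-bromo-6-hydroxy-4-methoxyphenyl)ethanone | CC(=O)c1c(Br)cc(OC)cc1O | intermediate
24 | (E)-1-(2-bromo-6-hydroxy-4-methoxyphenyl)-3-(dimethylamino)prop-2-en-1-one | CN(C)/C=C/C(=O)c1c(Br)cc(OC)cc1O | intermediate (not isolated)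
25 | 5-bromo-7-methoxy-4H-chromen-4-one | COc1cc(Br)c2c(=O)ccoc2c1 | intermediate
26 | 4-[(2S)-5-bromo-7-methoxy-4-oxo-3,4-dihydro-2H-chromen-2-yl]phenyl methanesulfonate | CS(=O)(=O)Oc1ccc([C@@H]2CC(=O)c3c(Br)cc(OC)cc3O2)cc1 | intermediate
27 | 4-[(2S)-5-bromo-4,7-dimethoxy-2H-chromen-2-yl]phenyl methanesulfonate | CS(=O)(=O)Oc1ccc([C@@H]2C=C(OC)c3c(Br)cc(OC)cc3O2)cc1 | intermediate (not isolated)
28 | methyl (2S,3S)-4-bromo-6-methoxy-2-[4-(methylsulfonyloxy)phenyl]-2,3-dihydro-1-benzofuran-3-carboxylate | CS(=O)(=O)Oc1ccc([C@H]2Oc3cc(OC)cc(Br)c3[C@@H]2C(=O)OC)cc1 | intermediate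
29 | 1,3-dioxoisoindolin-2-yl ester of acid 20 | CS(=O)(=O)Oc1ccc([C@@H]2Oc3cc(Cl)ccc3[C@H]2C(=O)ON2C(=O)c3ccccc3C2=O)cc1 | intermediate (not isolated)
30 | methyl (2S,3S)-4-[(2R,3R)-6-chloro-2-[4-(methylsulfonyloxy)phenyl]-2,3-dihydro-1-benzofuran-3-yl]-6-methoxy-2-[4-(methylsulfonyloxy)phenyl]-2,3-dihydro-1-benzofuran-3-carboxylate | Clc1ccc2c(c1)O[C@@H](c1ccc(OS(C)(=O)=O)cc1)[C@@H]2c1cc(OC)cc2c1[C@H](C(=O)OC)[C@@H](c1ccc(OS(C)(=O)=O)cc1)O2 | intermediate
31 | carboxylic acid corresponding to ester 30 | Clc1ccc2c(c1)O[C@@H](c1ccc(OS(C)(=O)=O)cc1)[C@@H]2c1cc(OC)cc2c1[C@H](C(=O)O)[C@@H](c1ccc(OS(C)(=O)=O)cc1)O2 | intermediate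
32 | 1,3-dioxoisoindolin-2-yl ester of acid 31 | Clc1ccc2c(c1)O[C@@H](c1ccc(OS(C)(=O)=O)cc1)[C@@H]2c1cc(OC)cc2c1[C@H](C(=O)ON1C(=O)c3ccccc3C1=O)[C@@H](c1ccc(OS(C)(=O)=O)cc1)O2 | intermediate (not isolated)
33 | 4-[(2R,3R)-6-chloro-3-[(2S,3S)-3-(3,5-dimethoxyphenyl)-6-methoxy-2-[4-(methylsulfonyloxy)phenyl]-2,3-dihydro-1-benzofuran-4-yl]-2,3-dihydro-1-benzofuran-2-yl]phenyl methanesulfonate | Clc1ccc2c(c1)O[C@@H](c1ccc(OS(C)(=O)=O)cc1)[C@@H]2c1cc(OC)cc2c1[C@H](c1cc(OC)cc(OC)c1)[C@@H](c1ccc(OS(C)(=O)=O)cc1)O2 | intermediate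
34 | 6-ethenyl analogue of 33 (vinyl in place of chlorine) | C=Cc1ccc2c(c1)O[C@@H](c1ccc(OS(C)(=O)=O)cc1)[C@@H]2c1cc(OC)cc2c1[C@H](c1cc(OC)cc(OC)c1)[C@@H](c1ccc(OS(C)(=O)=O)cc1)O2 | intermediate
35 | tris(methanesulfonate) hexamethyl ether of the target, E-stilbene | CS(=O)(=O)Oc1ccc([C@H]2Oc3c(OC)cc(/C=C/c4ccc5c(c4)O[C@@H](c4ccc(OS(C)(=O)=O)cc4)[C@@H]5c4cc(OC)cc5c4[C@H](c4cc(OC)cc(OC)c4)[C@@H](c4ccc(OS(C)(=O)=O)cc4)O5)cc3[C@@H]2c2cc(OC)cc(OC)c2)cc1 | intermediate
36 | hexamethyl ether of the target, three 4-hydroxyphenyl groups free | Oc1ccc([C@H]2Oc3c(OC)cc(/C=C/c4ccc5c(c4)O[C@@H](c4ccc(O)cc4)[C@@H]5c4cc(OC)cc5c4[C@H](c4cc(OC)cc(OC)c4)[C@@H](c4ccc(O)cc4)O5)cc3[C@@H]2c2cc(OC)cc(OC)c2)cc1 | intermediate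
37 | CNP0265934.1 | Oc1ccc([C@H]2Oc3c(O)cc(/C=C/c4ccc5c(c4)O[C@@H](c4ccc(O)cc4)[C@@H]5c4cc(O)cc5c4[C@H](c4cc(O)cc(O)c4)[C@@H](c4ccc(O)cc4)O5)cc3[C@@H]2c2cc(O)cc(O)c2)cc1 | target

**Counts and risks**

Total step count: 23. Longest linear sequence: 12 steps (steps 12 to 23, from 1-bromo-3,5-dimethoxybenzene).

Steps most likely to fail:

Step 5 (and its repeats, steps 10 and 16). The C3 iodanyl intermediate may lose a proton instead of undergoing the aryl shift (dehydrogenation to the flavone), the C2 aryl group may migrate in place of C4a, or the strong acid may open the pyranone reversibly and erode the C2 configuration. The fallback sets out from 7 and replaces the oxidative shift by a Wolff ring contraction. The lithium enolate of 7 (LiHMDS, THF, −78 °C, kept cold so that the C2 phenoxide is not expelled) is acylated with CF3CO2CH2CF3 to give 4-[(2S)-6-chloro-8-methoxy-4-oxo-3-(trifluoroacetyl)-3,4-dihydro-2H-chromen-2-yl]phenyl methanesulfonate F1. Detrifluoroacetylative diazo transfer (MsN3, Et3N, MeCN) then gives 4-[(2R)-6-chloro-3-diazo-8-methoxy-4-oxo-3,4-dihydro-2H-chromen-2-yl]phenyl methanesulfonate F2, which has the same spatial arrangement at C2 as 7 (the descriptor changes only through the priority rules). Irradiation of F2 in methanol (350 nm) expels nitrogen, C4a shifts to the carbene carbon C3, and methanol traps the ketene as the ester, formed partly as the cis epimer methyl (2S,3R)-5-chloro-7-methoxy-2-[4-(methylsulfonyloxy)phenyl]-2,3-dihydro-1-benzofuran-3-carboxylate F3. Brief treatment with catalytic NaOMe in MeOH at 0 °C equilibrates F3 to the trans ester, and the route is rejoined at 9.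

Step 17. Oxidative addition of the ortho-substituted aryl bromide to nickel may be slower than reduction of the activated ester, so the benzylic radical dimerises or is reduced, and radical capture may take place with poor facial selectivity at C3 of ring M. The fallback sets out from 20 and 28 and joins them without activated ester or zinc by metallaphotoredox decarboxylative arylation: Ir[dF(CF3)ppy]2(dtbbpy)PF6 (1 mol %), NiCl2·glyme, 4,4'-di-tert-butyl-2,2'-bipyridine, Cs2CO3, DMF, blue light, rt. The radical is then generated oxidatively from the carboxylate at a rate set by the light while the aryl bromide rests on nickel. This fallback makes no new compound (F0) and rejoins the route at 30.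

Step 19. The neighbouring C4 substituent may slow capture of the C3 radical of ring R, so that hydrogen abstraction (protodecarboxylation) competes, or may steer the aryl group cis to the C2 aryl group. The fallback changes the order of bond formation and sets out from 28, arylating ring R before C4 is substituted. Me3SnOH cleavage gives (2S,3S)-4-bromo-6-methoxy-2-[4-(methylsulfonyloxy)phenyl]-2,3-dihydro-1-benzofuran-3-carboxylic acid F4. N-Hydroxyphthalimide and DIC convert it into its 1,3-dioxoisoindolin-2-yl ester F5. Coupling of F5 with iodide 11 (NiBr2·glyme, bipyridine ligand, Zn, DMA, rt; the iodide reacts in preference to the hindered bromide) gives 4-[(2S,3S)-4-bromo-3-(3,5-dimethoxyphenyl)-6-methoxy-2,3-dihydro-1-benzofuran-2-yl]phenyl methanesulfonate F6. F6 is then joined to ester 29 (made from 20 as in step 17) under the conditions of step 17, and the route is rejoined at 33, steps 17 to 19 being replaced.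

**Further compounds**

F1 | step 5 | 4-[(2S)-6-chloro-8-methoxy-4-oxo-3-(trifluoroacetyl)-3,4-dihydro-2H-chromen-2-yl]phenyl methanesulfonate (C3 epimers and enol form) | CS(=O)(=O)Oc1ccc([C@H]2Oc3c(OC)cc(Cl)cc3C(=O)C2C(=O)C(F)(F)F)cc1
F2 | step 5 | 4-[(2R)-6-chloro-3-diazo-8-methoxy-4-oxo-3,4-dihydro-2H-chromen-2-yl]phenyl methanesulfonate | CS(=O)(=O)Oc1ccc([C@@H]2C(=[N+]=[N-])C(=O)c3cc(Cl)cc(OC)c3O2)cc1
F3 | step 5 | methyl (2S,3R)-5-chloro-7-methoxy-2-[4-(methylsulfonyloxy)phenyl]-2,3-dihydro-1-benzofuran-3-carboxylate (cis epimer of 9) | CS(=O)(=O)Oc1ccc([C@H]2Oc3c(OC)cc(Cl)cc3[C@H]2C(=O)OC)cc1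
F0 | step 17 | none | none
F4 | step 19 | (2S,3S)-4-bromo-6-methoxy-2-[4-(methylsulfonyloxy)phenyl]-2,3-dihydro-1-benzofuran-3-carboxylic acid | CS(=O)(=O)Oc1ccc([C@H]2Oc3cc(OC)cc(Br)c3[C@@H]2C(=O)O)cc1
F5 | step 19 | 1,3-dioxoisoindolin-2-yl ester of acid F4 | CS(=O)(=O)Oc1ccc([C@H]2Oc3cc(OC)cc(Br)c3[C@@H]2C(=O)ON2C(=O)c3ccccc3C2=O)cc1
F6 | step 19 | 4-[(2S,3S)-4-bromo-3-(3,5-dimethoxyphenyl)-6-methoxy-2,3-dihydro-1-benzofuran-2-yl]phenyl methanesulfonate | CS(=O)(=O)Oc1ccc([C@H]2Oc3cc(OC)cc(Br)c3[C@@H]2c2cc(OC)cc(OC)c2)cc1
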